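The route builds ring B last, from open-chain pieces. Ring B is a 2',4'-dioxygenated arene whose C3', flanked by both oxygens, bears the five-carbon chain of ring D, and only O2' may become the pyran oxygen. A vinylketene (from an alkenyl diazoketone) and a prenyl siloxyalkyne create this ring in one operation, forming four C–C bonds and delivering prenyl on C3', a free O2'–H and a silylated O4'. The precursor is an enantiopure chroman, rings A and C complete and C3 set by asymmetric hydrogenation, carrying an (E)-CH=CH–CO–CHN2 arm on C3. Selenium-mediated closure of ring D and desilylation finish the synthesis.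

Key step: step 14

Abbreviations: prenyl = 3-methylbut-2-en-1-yl; TIPS = triisopropylsilyl; MOM = methoxymethyl; ring B atoms are primed.
Remark: the spatial arrangement at C3 is unchanged from the chroman-3-carboxylic acid to the target; the descriptor reads S for the carboxyl-derived compounds and R for the alkenyl and aryl compounds only because the priorities change.
Remark: the (R)-BINAP ligand in step 8 is assigned by analogy with the sense known for tiglic-acid-type substrates; if the first run shows the opposite sense, the (S)-ligand is used and nothing else changes.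
Remark: ring D is closed with an electrophilic selenium reagent and not with a high-potential quinone, because a 2'-hydroxyisoflavan with an electron-rich ring A can lose hydride from C4 to such an oxidant and close to a pterocarpan.

Step 1
Reactants: 1 2,4,6-trihydroxybenzaldehyde; 2 prenyl bromide
Product: 3 2,4,6-trihydroxy-3-prenylbenzaldehyde
Conditions: 2 (1.0 equiv), DBU, THF, 0 °C → rt
Reagents that add atoms: none
Why: Base-mediated C-alkylation of the acylphloroglucinol anion (C-prenylation) puts the prenyl group on one of the two equivalent ring CH positions, and limiting the bromide to one equivalent should hold back double alkylation and O-alkylation.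

Step 2
Reactants: 3 2,4,6-trihydroxy-3-prenylbenzaldehyde
Product: 4 2-hydroxy-4,6-bis(methoxymethoxy)-3-prenylbenzaldehyde
Conditions: MOMCl (2.2 equiv), i-Pr2NEt, CH2Cl2, 0 °C
Reagents that add atoms: chloromethyl methyl ether, COCCl
Why: MOM ether formation should take the two more accessible hydroxyls, O4 and O6, because the hydroxyl wedged between the formyl and prenyl groups is the most hindered and stays locked in the hydrogen bond to the carbonyl.

Step 3
Reactants: 4 2-hydroxy-4,6-bis(methoxymethoxy)-3-prenylbenzaldehyde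
Product: 5 2-methoxy-4,6-bis(methoxymethoxy)-3-prenylbenzaldehyde
Conditions: MeI, K2CO3, DMF, rt → 40 °C
Reagents that add atoms: iodomethane, CI
Why: Williamson methylation of the one remaining, chelated phenol fixes the methyl group on the oxygen next to the prenyl group, which is the O5/C6 pattern of ring A.

Step 4
Reactants: 5 2-methoxy-4,6-bis(methoxymethoxy)-3-prenylbenzaldehyde
Product: 6 4,6-dihydroxy-2-methoxy-3-prenylbenzaldehyde
Conditions: HCl (aq., cat.), MeOH, 40 °C
Reagents that add atoms: none
Why: Acid-catalysed transacetalisation in methanol removes both MOM groups, which are labile because each phenol is conjugated with the formyl group, under conditions mild enough that the ortho-prenyl phenol should not cyclise.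

Step 5
Reactants: 6 4,6-dihydroxy-2-methoxy-3-prenylbenzaldehyde
Product: 7 6-hydroxy-2-methoxy-3-prenyl-4-(triisopropylsilyloxy)benzaldehyde
Conditions: i-Pr3SiCl (1.05 equiv), imidazole, CH2Cl2, 0 °C
Reagents that add atoms: chlorotriisopropylsilane, CC(C)[Si](Cl)(C(C)C)C(C)C
Why: Selective silylation of a 2,4-dihydroxybenzaldehyde-type diol goes to the hydroxyl para to the formyl group, since the ortho hydroxyl is tied up in the intramolecular hydrogen bond.

Step 6
Reactants: 7 6-hydroxy-2-methoxy-3-prenyl-4-(triisopropylsilyloxy)benzaldehyde; 8 acrolein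
Product: 10 5-methoxy-6-prenyl-7-(triisopropylsilyloxy)-2H-chromene-3-carbaldehyde, via oxa-Michael adduct 9 (not isolated)
Conditions: 8 (excess), K2CO3, 1,4-dioxane, reflux
Reagents that add atoms: none
Why: Oxa-Michael addition of the phenoxide to acrolein followed by intramolecular aldol condensation (the standard 2H-chromene-3-carbaldehyde annulation of salicylaldehydes) can only use the single free ortho hydroxyl, so ring C closes with prenyl at C6 and methoxy at C5.

Step 7
Reactants: 10 5-methoxy-6-prenyl-7-(triisopropylsilyloxy)-2H-chromene-3-carbaldehyde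
Product: 11 5-methoxy-6-prenyl-7-(triisopropylsilyloxy)-2H-chromene-3-carboxylic acid
Conditions: NaClO2, NaH2PO4, 2-methylbut-2-ene (large excess), t-BuOH/H2O, 0 °C → rt
Reagents that add atoms: sodium chlorite, [Na+].[O-]Cl=O
Why: Pinnick oxidation converts the enal into the acrylic acid without touching the ring alkene, and the excess 2-methylbut-2-ene scavenges hypochlorous acid before it can attack the prenyl group or the electron-rich arene.

Step 8
Reactants: 11 5-methoxy-6-prenyl-7-(triisopropylsilyloxy)-2H-chromene-3-carboxylic acid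
Product: 12 (3S)-5-methoxy-6-prenyl-7-(triisopropylsilyloxy)chroman-3-carboxylic acid
Conditions: H2 (pressure vessel), Ru(OAc)2[(R)-BINAP] (cat.), MeOH, rt
Reagents that add atoms: none
Why: Carboxylate-directed asymmetric hydrogenation of an α,β-unsaturated acid with a Ru–BINAP dicarboxylate catalyst sets C3 in the chelated substrate–catalyst complex, the ligand enantiomer choosing the alkene face, while the unfunctionalised trisubstituted prenyl alkene has no binding group and should stay intact.

Step 9
Reactants: 12 (3S)-5-methoxy-6-prenyl-7-(triisopropylsilyloxy)chroman-3-carboxylic acid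
Product: 14 (3S)-N-methoxy-N-methyl-5-methoxy-6-prenyl-7-(triisopropylsilyloxy)chroman-3-carboxamide, via acyl imidazole 13 (not isolated)
Conditions: 1,1'-carbonyldiimidazole, CH2Cl2, rt; then MeNH(OMe)·HCl, rt
Reagents that add atoms: N,O-dimethylhydroxylamine hydrochloride, CNOC.Cl
Why: Carbonyldiimidazole activation and aminolysis (Weinreb amide formation) proceed through the acyl imidazole under near-neutral conditions that should not epimerise C3.

Step 10
Reactants: 14 (3S)-N-methoxy-N-methyl-5-methoxy-6-prenyl-7-(triisopropylsilyloxy)chroman-3-carboxamide; 15 dimethyl (2-oxopropyl)phosphonate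
Product: 17 (E)-4-[(3R)-5-methoxy-6-prenyl-7-(triisopropylsilyloxy)chroman-3-yl]but-3-en-2-one, via chroman-3-carbaldehyde 16 (not isolated)
Conditions: i-Bu2AlH, THF, −78 °C; aq. KNaC4H4O6 work-up; crude 16 at once treated with 15, LiCl, i-Pr2NEt, MeCN, 0 °C → rt
Reagents that add atoms: none
Why: Hydride reduction of the Weinreb amide stops at the aldehyde through the chelated aluminium hemiaminal, and immediate Horner–Wadsworth–Emmons olefination under Masamune–Roush conditions gives the (E)-enone while keeping the exposure of the epimerisable, β-aryloxy aldehyde to base short and mild.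

Step 11
Reactants: 17 (E)-4-[(3R)-5-methoxy-6-prenyl-7-(triisopropylsilyloxy)chroman-3-yl]but-3-en-2-one
Product: 19 (E)-1-diazo-4-[(3R)-5-methoxy-6-prenyl-7-(triisopropylsilyloxy)chroman-3-yl]but-3-en-2-one, via trifluoroacetyl diketone 18 (not isolated)
Conditions: LiN(SiMe3)2, THF, −78 °C; CF3CO2CH2CF3, −78 °C; aq. HCl work-up; then MsN3, Et3N, H2O, MeCN, rt
Reagents that add atoms: methanesulfonyl azide, CS(=O)(=O)N=[N+]=[N-]
Why: Detrifluoroacetylative diazo transfer works because kinetic deprotonation takes the methyl group of the enone, the trifluoroacetyl group activates that carbon for attack by the sulfonyl azide and is then lost, and the γ-hydrogen at C3 is never removed.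

Step 12
Reactants: 20 4-methylpent-3-enoic acid
Product: 21 ethyl 4-methylpent-3-enoate
Conditions: EtI, K2CO3, DMF, rt
Reagents that add atoms: iodoethane, CCI
Why: Carboxylate O-alkylation under mild base gives the ethyl ester without the acid catalysis that would lactonise or isomerise this β,γ-unsaturated acid.

Step 13
Reactants: 21 ethyl 4-methylpent-3-enoate
Product: 24 triisopropyl[(5-methylhex-4-en-1-yn-1-yl)oxy]silane, via lithium dibromoenolate 22 (not isolated), via lithium ynolate 23 (not isolated)
Conditions: CH2Br2, lithium 2,2,6,6-tetramethylpiperidide, THF, −78 °C; 21; LiN(SiMe3)2; n-BuLi, −78 °C → rt; i-Pr3SiCl, −78 °C → rt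
Reagents that add atoms: dibromomethane, BrCBr; chlorotriisopropylsilane, CC(C)[Si](Cl)(C(C)C)C(C)C
Why: In the Kowalski ester homologation LiCHBr2 adds to the ester, the derived dibromo enolate undergoes bromine–lithium exchange and 1,2-shift of the prenyl group to the ynolate, and the hindered silyl chloride traps it on oxygen to give the siloxyalkyne.

Step 14
Reactants: 19 (E)-1-diazo-4-[(3R)-5-methoxy-6-prenyl-7-(triisopropylsilyloxy)chroman-3-yl]but-3-en-2-one; 24 triisopropyl[(5-methylhex-4-en-1-yn-1-yl)oxy]silane
Product: 29 6-[(3R)-5-methoxy-6-prenyl-7-(triisopropylsilyloxy)chroman-3-yl]-2-prenyl-3-(triisopropylsilyloxy)phenol, via vinylketene 25 (not isolated), via vinylcyclobutenone 26 (not isolated), via dienylketene 27 (not isolated), via cyclohexadienone 28 (not isolated)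
Conditions: 24 (1.5 equiv), hν (medium-pressure Hg lamp, Pyrex filter), ClCH2CH2Cl, rt; then 80 °C in the dark
Reagents that add atoms: none
Why: Light expels N2 from 19 and the alkenyl group shifts to the carbene carbon (photochemical Wolff rearrangement, forming C5'–C6') to give vinylketene 25, which adds alkyne 24 across its ketene C=C in a [2+2] step with the nucleophilic prenyl-bearing carbon bonding to the ketene carbonyl carbon (C2'–C3') and the siloxy carbon to the α-carbon (C4'–C5'), giving 26. Heating opens 26 by reversible conrotatory 4π cleavage to dienylketene 27, and the isomer with ketene and alkenyl group cis closes ring B by thermal disrotatory 6π electrocyclisation (C1'–C2') to 28, which tautomerises to phenol 29. The closest known reaction is the Danheiser benzannulation in its diazoketone form with trialkylsiloxyalkynes, which gives resorcinol monosilyl ethers. No stereocentre is formed in 29, since the sp3 centre of 26 and 28 is erased on aromatisation, and C3 of the chroman is a spectator whose hydrogen is not acidified in any intermediate. The one selectivity needed is the orientation of the [2+2] addition, and the polarised ynol ether secures it, so that prenyl ends on C3' with O2' free and O4' silylated. An excess of 24 and the absence of any free hydroxyl in 19 should keep the ketene from dimerising or being acylated away.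

Step 15
Reactants: 29 6-[(3R)-5-methoxy-6-prenyl-7-(triisopropylsilyloxy)chroman-3-yl]-2-prenyl-3-(triisopropylsilyloxy)phenol
Product: 31 (3R)-3-[2,2-dimethyl-5-(triisopropylsilyloxy)-2H-chromen-8-yl]-5-methoxy-6-prenyl-7-(triisopropylsilyloxy)chroman, via selenide 30 (not isolated)
Conditions: N-(phenylseleno)phthalimide (1.1 equiv), (±)-camphor-10-sulfonic acid (cat.), CH2Cl2, −78 → 0 °C; then mCPBA (1.1 equiv), −78 °C; i-Pr2NH, −78 °C → rt
Reagents that add atoms: none
Why: Acid-catalysed selenoetherification by the free O2'–H on the neighbouring prenyl alkene (6-endo, Markovnikov opening of the seleniranium ion) followed by selenoxide syn-elimination toward the only β-hydrogens, at the benzylic carbon, gives the 2,2-dimethyl-2H-chromene, whereas the ring A prenyl group has no neighbouring nucleophile, so its seleniranium ion should revert.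

Step 16
Reactants: 31 (3R)-3-[2,2-dimethyl-5-(triisopropylsilyloxy)-2H-chromen-8-yl]-5-methoxy-6-prenyl-7-(triisopropylsilyloxy)chroman
Product: 32 (3R)-3-(5-hydroxy-2,2-dimethyl-2H-chromen-8-yl)-5-methoxy-6-prenylchroman-7-ol (CNP0119857.1)
Conditions: Bu4NF (2.2 equiv), AcOH (2.2 equiv), THF, 0 °C → rt
Reagents that add atoms: none
Why: Fluoride cleavage of the two aryl silyl ethers, buffered with acetic acid so that the phenoxides are protonated at once, frees O7–H and O4'–H without affecting the chromene, the prenyl group or C3.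

Compound list
1 | 2,4,6-trihydroxybenzaldehyde | O=Cc1c(O)cc(O)cc1O | starting material
2 | prenyl bromide (1-bromo-3-methylbut-2-ene) | CC(C)=CCBr | starting material
3 | 2,4,6-trihydroxy-3-prenylbenzaldehyde | O=Cc1c(O)cc(O)c(CC=C(C)C)c1O | intermediate
4 | 2-hydroxy-4,6-bis(methoxymethoxy)-3-prenylbenzaldehyde | O=Cc1c(OCOC)cc(OCOC)c(CC=C(C)C)c1O | intermediate
5 | 2-methoxy-4,6-bis(methoxymethoxy)-3-prenylbenzaldehyde | O=Cc1c(OCOC)cc(OCOC)c(CC=C(C)C)c1OC | intermediate
6 | 4,6-dihydroxy-2-methoxy-3-prenylbenzaldehyde | O=Cc1c(O)cc(O)c(CC=C(C)C)c1OC | intermediate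
7 | 6-hydroxy-2-methoxy-3-prenyl-4-(triisopropylsilyloxy)benzaldehyde | O=Cc1c(O)cc(O[Si](C(C)C)(C(C)C)C(C)C)c(CC=C(C)C)c1OC | intermediate
8 | acrolein | C=CC=O | starting material
9 | 2-methoxy-6-(3-oxopropoxy)-3-prenyl-4-(triisopropylsilyloxy)benzaldehyde (oxa-Michael adduct) | O=CCCOc1cc(O[Si](C(C)C)(C(C)C)C(C)C)c(CC=C(C)C)c(OC)c1C=O | intermediate
10 | 5-methoxy-6-prenyl-7-(triisopropylsilyloxy)-2H-chromene-3-carbaldehyde | COc1c(CC=C(C)C)c(O[Si](C(C)C)(C(C)C)C(C)C)cc2c1C=C(C=O)CO2 | intermediate
11 | 5-methoxy-6-prenyl-7-(triisopropylsilyloxy)-2H-chromene-3-carboxylic acid | COc1c(CC=C(C)C)c(O[Si](C(C)C)(C(C)C)C(C)C)cc2c1C=C(C(=O)O)CO2 | intermediate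
12 | (3S)-5-methoxy-6-prenyl-7-(triisopropylsilyloxy)chroman-3-carboxylic acid | COc1c(CC=C(C)C)c(O[Si](C(C)C)(C(C)C)C(C)C)cc2c1C[C@H](C(=O)O)CO2 | intermediate
13 | (3S)-3-(imidazol-1-ylcarbonyl)-5-methoxy-6-prenyl-7-(triisopropylsilyloxy)chroman (acyl imidazole) | COc1c(CC=C(C)C)c(O[Si](C(C)C)(C(C)C)C(C)C)cc2c1C[C@H](C(=O)n1ccnc1)CO2 | intermediate
14 | (3S)-N-methoxy-N-methyl-5-methoxy-6-prenyl-7-(triisopropylsilyloxy)chroman-3-carboxamide | COc1c(CC=C(C)C)c(O[Si](C(C)C)(C(C)C)C(C)C)cc2c1C[C@H](C(=O)N(C)OC)CO2 | intermediate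
15 | dimethyl (2-oxopropyl)phosphonate | COP(=O)(CC(C)=O)OC | starting material
16 | (3S)-5-methoxy-6-prenyl-7-(triisopropylsilyloxy)chroman-3-carbaldehyde | COc1c(CC=C(C)C)c(O[Si](C(C)C)(C(C)C)C(C)C)cc2c1C[C@H](C=O)CO2 | intermediate
17 | (E)-4-[(3R)-5-methoxy-6-prenyl-7-(triisopropylsilyloxy)chroman-3-yl]but-3-en-2-one | COc1c(CC=C(C)C)c(O[Si](C(C)C)(C(C)C)C(C)C)cc2c1C[C@H](/C=C/C(C)=O)CO2 | intermediate
18 | (E)-1,1,1-trifluoro-6-[(3R)-5-methoxy-6-prenyl-7-(triisopropylsilyloxy)chroman-3-yl]hex-5-ene-2,4-dione | COc1c(CC=C(C)C)c(O[Si](C(C)C)(C(C)C)C(C)C)cc2c1C[C@H](/C=C/C(=O)CC(=O)C(F)(F)F)CO2 | intermediate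
19 | (E)-1-diazo-4-[(3R)-5-methoxy-6-prenyl-7-(triisopropylsilyloxy)chroman-3-yl]but-3-en-2-one | COc1c(CC=C(C)C)c(O[Si](C(C)C)(C(C)C)C(C)C)cc2c1C[C@H](/C=C/C(=O)C=[N+]=[N-])CO2 | intermediate
20 | 4-methylpent-3-enoic acid | CC(C)=CCC(=O)O | starting material
21 | ethyl 4-methylpent-3-enoate | CCOC(=O)CC=C(C)C | intermediate
22 | lithium 1,1-dibromo-5-methylhexa-1,4-dien-2-olate | CC(C)=CCC([O-])=C(Br)Br.[Li+] | intermediate
23 | lithium 5-methylhex-4-en-1-yn-1-olate | CC(C)=CCC#C[O-].[Li+] | intermediate
24 | triisopropyl[(5-methylhex-4-en-1-yn-1-yl)oxy]silane | CC(C)=CCC#CO[Si](C(C)C)(C(C)C)C(C)C | intermediate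
25 | (E)-4-[(3R)-5-methoxy-6-prenyl-7-(triisopropylsilyloxy)chroman-3-yl]buta-1,3-dien-1-one (vinylketene) | COc1c(CC=C(C)C)c(O[Si](C(C)C)(C(C)C)C(C)C)cc2c1C[C@H](/C=C/C=C=O)CO2 | intermediate
26 | 4-{(E)-2-[(3R)-5-methoxy-6-prenyl-7-(triisopropylsilyloxy)chroman-3-yl]ethenyl}-2-prenyl-3-(triisopropylsilyloxy)cyclobut-2-en-1-one (ring sp3 centre unassigned) | COc1c(CC=C(C)C)c(O[Si](C(C)C)(C(C)C)C(C)C)cc2c1C[C@H](/C=C/C1C(=O)C(CC=C(C)C)=C1O[Si](C(C)C)(C(C)C)C(C)C)CO2 | intermediate
27 | (5E)-6-[(3R)-5-methoxy-6-prenyl-7-(triisopropylsilyloxy)chroman-3-yl]-2-prenyl-3-(triisopropylsilyloxy)hexa-1,3,5-trien-1-one, ketene and alkenyl group cis on the central alkene (dienylketene) | COc1c(CC=C(C)C)c(O[Si](C(C)C)(C(C)C)C(C)C)cc2c1C[C@H](/C=C/C=C(O[Si](C(C)C)(C(C)C)C(C)C)\C(CC=C(C)C)=C=O)CO2 | intermediate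
28 | 6-[(3R)-5-methoxy-6-prenyl-7-(triisopropylsilyloxy)chroman-3-yl]-2-prenyl-3-(triisopropylsilyloxy)cyclohexa-2,4-dien-1-one (ring sp3 centre unassigned) | COc1c(CC=C(C)C)c(O[Si](C(C)C)(C(C)C)C(C)C)cc2c1C[C@H](C1C=CC(O[Si](C(C)C)(C(C)C)C(C)C)=C(CC=C(C)C)C1=O)CO2 | intermediate
29 | 6-[(3R)-5-methoxy-6-prenyl-7-(triisopropylsilyloxy)chroman-3-yl]-2-prenyl-3-(triisopropylsilyloxy)phenol | COc1c(CC=C(C)C)c(O[Si](C(C)C)(C(C)C)C(C)C)cc2c1C[C@H](c1ccc(O[Si](C(C)C)(C(C)C)C(C)C)c(CC=C(C)C)c1O)CO2 | intermediate
30 | (3R)-3-[2,2-dimethyl-3-(phenylselanyl)-5-(triisopropylsilyloxy)chroman-8-yl]-5-methoxy-6-prenyl-7-(triisopropylsilyloxy)chroman (selenium-bearing centre unassigned) | COc1c(CC=C(C)C)c(O[Si](C(C)C)(C(C)C)C(C)C)cc2c1C[C@H](c1ccc(O[Si](C(C)C)(C(C)C)C(C)C)c3c1OC(C)(C)C([Se]c1ccccc1)C3)CO2 | intermediate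
31 | (3R)-3-[2,2-dimethyl-5-(triisopropylsilyloxy)-2H-chromen-8-yl]-5-methoxy-6-prenyl-7-(triisopropylsilyloxy)chroman | COc1c(CC=C(C)C)c(O[Si](C(C)C)(C(C)C)C(C)C)cc2c1C[C@H](c1ccc(O[Si](C(C)C)(C(C)C)C(C)C)c3c1OC(C)(C)C=C3)CO2 | intermediate
32 | (3R)-3-(5-hydroxy-2,2-dimethyl-2H-chromen-8-yl)-5-methoxy-6-prenylchroman-7-ol | COc1c(CC=C(C)C)c(O)cc2c1C[C@H](c1ccc(O)c3c1OC(C)(C)C=C3)CO2 | target

Total step count: 16. Longest linear sequence: 14 steps (steps 1 to 11, then 14 to 16); steps 12 and 13 are the two-step branch to alkyne 24.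

Steps most likely to fail

Step 14. The irradiation may degrade the electron-rich chroman or the skipped enyne, the ketene may dimerise or acylate the product phenol, or the cascade may stall at the cyclobutenone. The fallback sets out from diazoketone 19 and comes back at vinylketene 25, and so at phenol 29. The ketene is made in the dark from a stored precursor. Silver benzoate (AgO2CPh) and Et3N in aqueous THF bring about the Wolff rearrangement with capture by water (Arndt–Eistert homologation), which should give (E)-4-[(3R)-5-methoxy-6-prenyl-7-(triisopropylsilyloxy)chroman-3-yl]but-3-enoic acid F1. Oxalyl chloride with a trace of DMF should convert it into (E)-4-[(3R)-5-methoxy-6-prenyl-7-(triisopropylsilyloxy)chroman-3-yl]but-3-enoyl chloride F2. Slow addition of F2 to Et3N and alkyne 24 in toluene at 80–110 °C should regenerate 25 by dehydrochlorination at a low standing concentration, after which the same cycloaddition and electrocyclisation sequence leads to 29.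

Step 15. The selenium electrophile may add to the ring A prenyl alkene or the arene, closure may go 5-exo in place of 6-endo, or the alkenes may be epoxidised during the oxidation. The fallback sets out from phenol 29 and comes back at chromene 31. It is an aerobic palladium-catalysed oxidative cyclisation (Pd(dba)2, KHCO3, air, DMSO/H2O, 60 °C), known for ortho-prenyl phenols. The phenoxide adds to the palladium-bound prenyl alkene in the 6-endo sense, and β-hydride elimination from the benzylic carbon should give 31 directly. This fallback makes no compound outside the list (F0).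

Step 13. The carbenoid base may enolise the doubly activated α-CH2 of ester 21 instead of adding to its carbonyl, and excess alkyllithium may deprotonate the skipped enyne. The fallback sets out from prenyl bromide 2 and comes back at lithium ynolate 23. CuCl-catalysed coupling of 2 with HC≡CMgBr in THF should give 5-methylhex-4-en-1-yne F3. Deprotonation with n-BuLi and oxidation of the lithium acetylide with LiOOt-Bu (from t-BuOOH and LiN(SiMe3)2) at −78 → 0 °C should give 23, which is silylated with i-Pr3SiCl as in step 13 to give 24.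

Further compounds
F1 | step 14 | (E)-4-[(3R)-5-methoxy-6-prenyl-7-(triisopropylsilyloxy)chroman-3-yl]but-3-enoic acid | COc1c(CC=C(C)C)c(O[Si](C(C)C)(C(C)C)C(C)C)cc2c1C[C@H](/C=C/CC(=O)O)CO2
F2 | step 14 | (E)-4-[(3R)-5-methoxy-6-prenyl-7-(triisopropylsilyloxy)chroman-3-yl]but-3-enoyl chloride | COc1c(CC=C(C)C)c(O[Si](C(C)C)(C(C)C)C(C)C)cc2c1C[C@H](/C=C/CC(=O)Cl)CO2
F0 | step 15 | none | none
F3 | step 13 | 5-methylhex-4-en-1-yne | CC(C)=CCC#C
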